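**Plan**
1. Retrosynthetic cuts, in order: the allylic alcohol goes back to the acrylate; the C5–vinyl bond (Heck) goes back to C5–Br; trans goes back to cis at C2; then the C2–C3 bond of the dihydrofuran ring is cut; last the O1–C2 ether bond. This leaves 2'-hydroxy-3'-methoxyacetophenone, veratryl chloride and methyl acrylate.
2. Enabling feature: C2 is α to O1 and benzylic to the electron-rich 3,4-dimethoxyphenyl ring. It lies 1,5 to C3 across O1–C7a–C3a of benzo ring A, so its C–H bond is the best hydride donor within reach of a carbene at C3.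
3. Forward: ring A is brominated at the future C5 and O-alkylated. The acetyl carbon, which already carries C3 and its methyl group, becomes a hydrazone and then a diazoalkane. Rhodium-catalysed loss of N2 closes the only new ring by 1,5 C–H insertion. The side chain is added last.
4. Stereochemistry: C3 comes from the chiral dirhodium catalyst. C2 is formed cis under kinetic control and is then equilibrated by acid to trans under control of C3. The E-alkene comes from the Heck reaction.
5. Helpers: the hydrazone nitrogens leave as N2. Bromine holds the place of the alkene, which would intercept the diazoalkane or carbene and would not survive the acid step.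

Key step: step 4

Assumption: the sense of induction given for Rh2(S-PTAD)4 (tetrakis[(S)-(1-adamantyl)(phthalimido)acetato]dirhodium), C3 = S, is inferred by analogy with related phthalimido-carboxylate dirhodium catalysts. Both catalyst enantiomers are sold, and Rh2(R-PTAD)4 would be used if the sense proved opposite.

Step 1
Reactants: 1 1-(2-hydroxy-3-methoxyphenyl)ethan-1-one
Product: 2 1-(5-bromo-2-hydroxy-3-methoxyphenyl)ethan-1-one
Conditions: NBS (1.05 equiv), MeCN, 0 °C to rt
Reagents that add atoms: N-bromosuccinimide, O=C1CCC(=O)N1Br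
Why: Electrophilic aromatic bromination, in which the free phenol directs to its only open ortho/para site (para to OH, meta to acetyl, the future C5) and cold NBS in MeCN avoids α-bromination of the ketone.

Step 2
Reactants: 2 1-(5-bromo-2-hydroxy-3-methoxyphenyl)ethan-1-one; 3 4-(chloromethyl)-1,2-dimethoxybenzene (veratryl chloride)
Product: 4 1-{5-bromo-2-[(3,4-dimethoxyphenyl)methoxy]-3-methoxyphenyl}ethan-1-one
Conditions: K2CO3 (2 equiv), KI (10 mol %), DMF, 60 °C
Reagents that add atoms: none
Why: Williamson ether synthesis, in which the phenoxide displaces the reactive benzylic halide, forms O1–C2 and places the CH2 group 1,5 to the ketone carbon.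

Step 3
Reactants: 4 1-{5-bromo-2-[(3,4-dimethoxyphenyl)methoxy]-3-methoxyphenyl}ethan-1-one
Product: 5 (E)-hydrazone of ketone 4 (NH2 anti to the aryl group; the C=N geometry is of no consequence)
Conditions: N2H4·H2O (10 equiv), AcOH (cat.), EtOH, 80 °C
Reagents that add atoms: hydrazine monohydrate, NN.O
Why: Hydrazone condensation of an aryl methyl ketone, in which the large excess of hydrazine suppresses azine formation and the aryl bromide and ethers are inert.

Step 4
Reactants: 5 (E)-hydrazone of ketone 4
Product: 7 (2R,3S)-5-bromo-2-(3,4-dimethoxyphenyl)-7-methoxy-3-methyl-2,3-dihydro-1-benzofuran (cis), via diazoalkane 6 (not isolated)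
Conditions: MnO2 (8 equiv), CH2Cl2, 0 °C, cold filtration through Celite; filtrate added over 1 h to Rh2(S-PTAD)4 (1 mol %), CH2Cl2, −20 °C to rt
Reagents that add atoms: none
Why: MnO2 dehydrogenates 5 to the 1-aryldiazoethane 6, from which Rh2(S-PTAD)4 expels N2 to leave a rhodium-bound aryl/methyl (donor/donor) carbene at C3; this carbon takes a hydride from the O1–CH2 group lying 1,5 to it, and the resulting oxocarbenium/alkylrhodium pair collapses at once, forming C2–C3 and releasing the catalyst. The closest known reaction type is the enantioselective intramolecular C–H insertion of donor/donor rhodium carbenes made from hydrazones of 2-(benzyloxy)aryl ketones, which gives cis-2,3-disubstituted 2,3-dihydrobenzofurans. The one ring that closes (O1–C2–C3–C3a–C7a) does so by 1,5 C–H insertion, and its second stage is formally a 5-endo-trig attack of the C3–Rh σ bond on the O1=C2 oxocarbenium ion, which is feasible because the ortho-disubstituted ring A holds the two carbons in contact. C3 is controlled by the catalyst, whose phthalimide/adamantyl wall leaves one carbene face open to the incoming hydride, and C2 is controlled by the compact transition state, in which the veratryl group turns away from the ligand wall and ends cis to the methyl group (this centre is corrected in step 5, so only the fidelity at C3 matters). The step needs chemoselectivity for insertion over the 1,2-hydride shift from the methyl group, azine formation and attack on the veratryl π system; this is secured by the high hydride-donor ability of the C2–H bonds (α to O1, benzylic to a para-methoxy arene), by the absence of any alkene (C5 carries only Br), and by slow addition of cold 6.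

Step 5
Reactants: 7 (2R,3S)-5-bromo-2-(3,4-dimethoxyphenyl)-7-methoxy-3-methyl-2,3-dihydro-1-benzofuran (cis)
Product: 9 (2S,3S)-5-bromo-2-(3,4-dimethoxyphenyl)-7-methoxy-3-methyl-2,3-dihydro-1-benzofuran (trans), via benzylic cation 8 (not isolated)
Conditions: CF3CO2H (5 equiv), CH2Cl2, 0 °C to rt
Reagents that add atoms: none
Why: Acid-mediated C2 epimerisation of a 2-aryl-2,3-dihydrobenzofuran, in which protonation of O1 and reversible heterolysis of O1–C2 give the para-methoxy-stabilised cation 8, and reclosure by the phenol oxygen under thermodynamic control places the aryl group trans to the untouched C3 methyl group.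

Step 6
Reactants: 9 (2S,3S)-5-bromo-2-(3,4-dimethoxyphenyl)-7-methoxy-3-methyl-2,3-dihydro-1-benzofuran; 10 methyl acrylate
Product: 11 methyl (E)-3-[(2S,3S)-2-(3,4-dimethoxyphenyl)-7-methoxy-3-methyl-2,3-dihydro-1-benzofuran-5-yl]prop-2-enoate
Conditions: Pd(OAc)2 (5 mol %), P(o-tol)3 (10 mol %), Et3N (2 equiv), DMF, 100 °C
Reagents that add atoms: none
Why: Mizoroki–Heck reaction, in which zerovalent palladium adds oxidatively to C5–Br, syn insertion at the acrylate terminus and syn β-hydride elimination give the E-cinnamate, and the basic medium leaves C2 and C3 alone.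

Step 7
Reactants: 11 methyl (E)-3-[(2S,3S)-2-(3,4-dimethoxyphenyl)-7-methoxy-3-methyl-2,3-dihydro-1-benzofuran-5-yl]prop-2-enoate
Product: 12 (E)-3-[(2S,3S)-2-(3,4-dimethoxyphenyl)-7-methoxy-3-methyl-2,3-dihydro-1-benzofuran-5-yl]prop-2-en-1-ol
Conditions: i-Bu2AlH (2.5 equiv), CH2Cl2, −78 °C to 0 °C; aq. KNaC4H4O6
Reagents that add atoms: none
Why: 1,2-Reduction of an α,β-unsaturated ester by i-Bu2AlH gives the allylic alcohol with alkene geometry and stereocentres unchanged, and the non-acidic tartrate work-up protects the cinnamyl alcohol and C2.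

**Compound list**
1 | 1-(2-hydroxy-3-methoxyphenyl)ethan-1-one | CC(=O)c1cccc(OC)c1O | starting material
2 | 1-(5-bromo-2-hydroxy-3-methoxyphenyl)ethan-1-one | CC(=O)c1cc(Br)cc(OC)c1O | intermediate
3 | 4-(chloromethyl)-1,2-dimethoxybenzene (veratryl chloride) | COc1ccc(CCl)cc1OC | starting material
4 | 1-{5-bromo-2-[(3,4-dimethoxyphenyl)methoxy]-3-methoxyphenyl}ethan-1-one | CC(=O)c1cc(Br)cc(OC)c1OCc1ccc(OC)c(OC)c1 | intermediate
5 | (E)-hydrazone of 4 | C/C(=N\N)c1cc(Br)cc(OC)c1OCc1ccc(OC)c(OC)c1 | intermediate
6 | 5-bromo-1-(1-diazoethyl)-2-[(3,4-dimethoxyphenyl)methoxy]-3-methoxybenzene (not isolated) | CC(=[N+]=[N-])c1cc(Br)cc(OC)c1OCc1ccc(OC)c(OC)c1 | intermediate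
7 | (2R,3S)-5-bromo-2-(3,4-dimethoxyphenyl)-7-methoxy-3-methyl-2,3-dihydro-1-benzofuran (cis) | COc1ccc([C@@H]2Oc3c(OC)cc(Br)cc3[C@@H]2C)cc1OC | intermediate
8 | 2-(5-bromo-2-hydroxy-3-methoxyphenyl)-1-(3,4-dimethoxyphenyl)propan-1-ylium; the methyl-bearing carbon keeps the arrangement it has in 7 (not isolated) | COc1ccc([CH+][C@@H](C)c2cc(Br)cc(OC)c2O)cc1OC | intermediate
9 | (2S,3S)-5-bromo-2-(3,4-dimethoxyphenyl)-7-methoxy-3-methyl-2,3-dihydro-1-benzofuran (trans) | COc1ccc([C@H]2Oc3c(OC)cc(Br)cc3[C@@H]2C)cc1OC | intermediate
10 | methyl acrylate | C=CC(=O)OC | starting material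
11 | methyl (E)-3-[(2S,3S)-2-(3,4-dimethoxyphenyl)-7-methoxy-3-methyl-2,3-dihydro-1-benzofuran-5-yl]prop-2-enoate | COc1ccc([C@H]2Oc3c(OC)cc(/C=C/C(=O)OC)cc3[C@@H]2C)cc1OC | intermediate
12 | (E)-3-[(2S,3S)-2-(3,4-dimethoxyphenyl)-7-methoxy-3-methyl-2,3-dihydro-1-benzofuran-5-yl]prop-2-en-1-ol | COc1ccc([C@H]2Oc3c(OC)cc(/C=C/CO)cc3[C@@H]2C)cc1OC | target

Total step count: 7. Longest linear sequence: 7 (from 1).

**Steps most likely to fail**

Step 4. Three things may go wrong. The 1,2-hydride shift from the methyl group of the carbene or diazoalkane may outrun insertion. The diazoalkane may couple to the azine. The catalyst may discriminate poorly between the methyl and aryl flanks of the carbene.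

The fallback sets out from 4 and returns at 9, so it replaces steps 3 to 5. It exchanges the methyl group for an ester. The ester has no β-hydrogen, makes the carbene a donor/acceptor carbene, allows base epimerisation, and is reduced to the methyl group afterwards.
- Ketone 4 is oxidised with SeO2 in pyridine at 100 °C to the arylglyoxylic acid F1.
- F1 is esterified (MeI, K2CO3, DMF) to the methyl arylglyoxylate F2.
- F2 is condensed with TsNHNH2 to the tosylhydrazone F3.
- F3 is treated with DBU in CH2Cl2 (Bamford–Stevens type loss of sulfinate) to give the aryldiazoacetate F4.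
- Rh2(R-PTTL)4 (tetrakis[N-phthaloyl-(R)-tert-leucinato]dirhodium, the series expected by analogy to give 2S) in toluene at −60 °C closes the same C2–C3 bond by C–H insertion. This gives the cis ester F5, in which C2 is now the centre that is kept.
- NaOMe in MeOH epimerises C3 to give the trans ester F6.
- LiAlH4 (THF, 0 °C) gives the primary alcohol F7.
- TsCl in pyridine gives the tosylate F8.
- LiEt3BH (THF, 0 °C) replaces the tosylate by hydride to give 9.

Step 5. Cation 8 may lose the C3 proton or undergo a 1,2-hydride shift, which would erode the configuration at C3. It may also alkylate another electron-rich arene and give oligomers.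

The fallback sets out from 7 and returns at 9. It replaces the cationic path by a neutral radical-chain epimerisation at C2 through reversible hydrogen-atom transfer (polarity-reversal catalysis). The conditions are Ph3SiSH (10 mol %) and t-BuON=NOt-Bu (5 mol %) in benzene at 60 °C. The electrophilic thiyl radical abstracts the weakest and most hydridic C–H, which is C2–H (α-oxy and benzylic). The planar radical takes hydrogen back from the thiol until the trans isomer prevails. This fallback makes no new compound (F0).

Step 6. Oxidative addition to the electron-rich aryl bromide may be slow, with catalyst decay or hydrodebromination taking over.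

The fallback sets out from 9 and returns at 11. It builds the alkene by olefination instead of cross-coupling. Bromine–lithium exchange (n-BuLi, THF, −78 °C) followed by DMF gives the 5-carbaldehyde F9. A Horner–Wadsworth–Emmons reaction with trimethyl phosphonoacetate (NaH, THF, 0 °C) then gives the E-ester 11.

**Further compounds**
F1 | step 4 | 2-{5-bromo-2-[(3,4-dimethoxyphenyl)methoxy]-3-methoxyphenyl}-2-oxoacetic acid | OC(=O)C(=O)c1cc(Br)cc(OC)c1OCc1ccc(OC)c(OC)c1
F2 | step 4 | methyl 2-{5-bromo-2-[(3,4-dimethoxyphenyl)methoxy]-3-methoxyphenyl}-2-oxoacetate | COC(=O)C(=O)c1cc(Br)cc(OC)c1OCc1ccc(OC)c(OC)c1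
F3 | step 4 | N-tosylhydrazone of F2 (C=N geometry of no consequence) | COC(=O)C(=NNS(=O)(=O)c1ccc(C)cc1)c1cc(Br)cc(OC)c1OCc1ccc(OC)c(OC)c1
F4 | step 4 | methyl 2-{5-bromo-2-[(3,4-dimethoxyphenyl)methoxy]-3-methoxyphenyl}-2-diazoacetate | COC(=O)C(=[N+]=[N-])c1cc(Br)cc(OC)c1OCc1ccc(OC)c(OC)c1
F5 | step 4 | methyl (2S,3R)-5-bromo-2-(3,4-dimethoxyphenyl)-7-methoxy-2,3-dihydro-1-benzofuran-3-carboxylate (cis) | COc1ccc([C@H]2Oc3c(OC)cc(Br)cc3[C@H]2C(=O)OC)cc1OC
F6 | step 4 | methyl (2S,3S)-5-bromo-2-(3,4-dimethoxyphenyl)-7-methoxy-2,3-dihydro-1-benzofuran-3-carboxylate (trans) | COc1ccc([C@H]2Oc3c(OC)cc(Br)cc3[C@@H]2C(=O)OC)cc1OC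
F7 | step 4 | [(2S,3R)-5-bromo-2-(3,4-dimethoxyphenyl)-7-methoxy-2,3-dihydro-1-benzofuran-3-yl]methanol (trans) | COc1ccc([C@H]2Oc3c(OC)cc(Br)cc3[C@@H]2CO)cc1OC
F8 | step 4 | [(2S,3R)-5-bromo-2-(3,4-dimethoxyphenyl)-7-methoxy-2,3-dihydro-1-benzofuran-3-yl]methyl 4-methylbenzenesulfonate (trans) | COc1ccc([C@H]2Oc3c(OC)cc(Br)cc3[C@@H]2COS(=O)(=O)c4ccc(C)cc4)cc1OC
F0 | step 5 | none | none
F9 | step 6 | (2S,3S)-2-(3,4-dimethoxyphenyl)-7-methoxy-3-methyl-2,3-dihydro-1-benzofuran-5-carbaldehyde | COc1ccc([C@H]2Oc3c(OC)cc(C=O)cc3[C@@H]2C)cc1OC
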